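In a one-step world target would rise as substrate falls, but the alpha run reads 4 % substrate and 0 % target at 8.00 min, so 96.0 % of the charge then stands in forms not read.

| setting | alpha | epsilon | Wednesday's | Tuesday's | Sunday's | Thursday's |
|---|---|---|---|---|---|---|
| substrate | 10 mM | 10 mM | 10 mM | 10 mM | 10 mM | 10 mM |
| capture agent | 1.4 mM | 2.2 mM | 1.00 mM | 1.00 mM | 1.00 mM | 1.00 mM |
| temperature | 91 °C | 116 °C | 80 °C | 110 °C | 125 °C | 95 °C |
| remark | run made earlier | run made earlier |  |  |  |  |
| time |  |  | 40 min | 40 min | 40 min | 40 min |

- alpha (time / min: target / %, substrate / %): 1.33: 0, 55; 2.50: 0, 33; 4.00: 0, 20; 6.00: 0, 10; 8.00: 0, 4; 12.0: 3, 0; 20.0: 6, 2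
- epsilon (time / min: target / %, substrate / %): 0.250: 0, 48; 0.833: 1, 14; 1.50: 5, 2; 2.50: 14, 0; 3.00: 17, 0; 4.00: 27, 0; 5.00: 37, 1

(each reading ± 1.5 percentage points)

- the flask that comes out highest in amount of target, in percent of the substrate charged, or "all alike" when all lie within 1.5 percentage points (Wednesday's / Tuesday's / Sunday's / Thursday's / all alike)
- target at the end, in percent of the substrate charged, Wednesday's
- target at the end, in percent of the substrate charged, Tuesday's
- target at the end, in percent of the substrate charged, Sunday's
- target at the end, in percent of the substrate charged, Thursday's

For whoever takes over these four flasks: substrate goes early, and target comes late. In the epsilon run substrate is down to 2 % at 1.50 min, and target then climbs nearly straight at 0.0920 /min of the charge. At that mean the whole charge would take 10.9 min, longer than the substrate lasts, so the rate-limiting step stands behind the substrate. Over 40 min that slope gives 3.68; this product of late mean slope and time allowed is the fill number. The alpha run gives 0.00375 /min and so 0.150, though its rise of 3 percentage points stands against a scatter of 1.5 points.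

A flask still on a steady rise at the stop should stand somewhat under its fill number, since the straight mean ignores the lag; epsilon's 3.68, above one, means that its straight rise would reach the whole charge inside 40 min. This reckoning puts Wednesday's, colder than alpha, under 0.150 and Thursday's, hotter than alpha, over it, both still growing at the stop, so their time must not be touched. Tuesday's, cooler than epsilon, and Sunday's, the hottest, should be finished and can wait. The forecast, holding that target “appears only after a lag”, names Sunday's and gives 3 %, 76 %, 82 % and 21 % for Wednesday's, Tuesday's, Sunday's and Thursday's.

Sunday's comes highest, at 90.4 %, with Tuesday's at 84.7 %, and Sunday's homo dimer stands at 6.47 % against 11.2 % in Tuesday's.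

    substrate → intermediate A (k = 0.0260 /s, Ea = 97.0 kJ/mol)
    intermediate B → target (k = 0.00260 /s, Ea = 98.0 kJ/mol)
    intermediate B + capture agent → trapped intermediate (k = 0.130 /M/s, Ea = 82.0 kJ/mol)
    intermediate A → intermediate B (k = 0.00330 /s, Ea = 119 kJ/mol)
    2 substrate → homo dimer (k = 0.340 /M/s, Ea = 45.0 kJ/mol)
    (constants at 110 °C)

Thursday's gives 39.0 %, 18 points above the forecast. Its second-half slope gives a fill number of 0.481, above 0.150 and below one, and its target stands under that number. Wednesday's second-half slope gives 0.0458, under 0.150 and under epsilon's 3.68, and its target stands at 2.92 %.

The earlier runs and the new flask are calculated with constants of no real substance; scatter was added.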